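**Retrosynthetic overview**

1. Target 13 ⇐ oxirane 12 (Ph3PCl2, two inversions give the cis-dichloride) ⇐ epoxy aldehyde 11 (Takai olefination) ⇐ cyclohexenecarbaldehyde 10 (face-selective epoxidation; the oxirane is a temporary ring).
2. 10 ⇐ (R)-2,6-dimethylcyclohepta-2,5-dien-1-ol 9 by a Br+-triggered semipinacol ring contraction: C7 moves from C1 to C2 and C1 leaves the ring as CHO. This one step makes the cyclohexane, the quaternary carbon, the C–Br centre and the one-carbon handle for the bromoethenyl group.
3. Enabling feature: in the seven-membered ring of 9 the C1–C7 bond stands roughly 60° out of the C2=C3 plane (in a cyclohexenol it lies nearly in the plane), anti-periplanar to a bromonium ion on the OH face. The methyl on C2 makes C2 the cationic terminus and, through A1,2 strain, turns the carbinol H into the alkene plane.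
4. 9 ⇐ ring-closing metathesis of trienol 8 ⇐ catalytic asymmetric 2-methylallylboration of (Z)-enal 5 ⇐ carbomagnesiation/allylation of propargyl alcohol.
5. Ring order: cycloheptadiene (step 4), cyclohexene by contraction (step 5), oxirane (step 6, opened in step 8). One stereocentre comes from catalysis (step 3); all four of 13 are relayed from it.

Key step: step 5

Remark: the (R)-phosphoric acid is assumed to deliver the 2-methylallyl group to the Re face of enal 5, as it does with aryl and alkenyl aldehydes; everything downstream depends only on 8 being (R).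

**Route**

Step 1
Reactants: 1 prop-2-yn-1-ol (propargyl alcohol); 2 3-bromoprop-1-ene (allyl bromide)
Product: 4 (Z)-2-methylhexa-2,5-dien-1-ol, via magnesium chelate 3 (not isolated)
Conditions: MeMgBr (2.5 equiv), CuI (10 mol %), Et2O, −10 °C → rt; then 2 (2 equiv), 0 °C → rt; aq NH4Cl
Reagents that add atoms: methylmagnesium bromide, C[Mg]Br
Why: Copper-catalysed anti-carbomagnesiation of the propargylic alkoxide should place CH3 on C2 and Mg on C3, held cis to CH2O in the five-membered chelate 3, and copper-mediated allylation of the alkenyl–Mg bond with retention should fix the Z-trisubstituted alkene that later lets the seven-membered ring close.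

Step 2
Reactants: 4 (Z)-2-methylhexa-2,5-dien-1-ol
Product: 5 (Z)-2-methylhexa-2,5-dienal
Conditions: activated MnO2 (15 equiv), CH2Cl2, 0 °C → rt; filtered and used as a solution
Reagents that add atoms: none
Why: Activated MnO2 oxidises only the allylic alcohol, under neutral heterogeneous conditions that should leave the Z-enal geometry and the skipped diene untouched.

Step 3
Reactants: 5 (Z)-2-methylhexa-2,5-dienal; 6 4,4,5,5-tetramethyl-2-(2-methylprop-2-en-1-yl)-1,3,2-dioxaborolane
Product: 8 (4Z,6R)-5,8-dimethylnona-1,4,8-trien-6-ol, via pinacol borate ester 7 (not isolated)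
Conditions: 6 (1.3 equiv), (R)-TRIP [(R)-3,3'-bis(2,4,6-triisopropylphenyl)-BINOL hydrogen phosphate] (5 mol %), 4 Å MS, toluene, −30 °C; aq NaHCO3 work-up
Reagents that add atoms: none
Why: Chiral phosphoric acid-catalysed allylboration through a closed chair transition state should add the 2-methylallyl group by its γ-carbon to the Re face of the aldehyde and set the (R)-carbinol, the only stereocentre introduced by catalysis; hydrolysis of borate 7 on work-up frees the alcohol.

Step 4
Reactants: 8 (4Z,6R)-5,8-dimethylnona-1,4,8-trien-6-ol
Product: 9 (R)-2,6-dimethylcyclohepta-2,5-dien-1-ol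
Conditions: second-generation Ru–NHC isopropoxybenzylidene metathesis catalyst (3 mol %), 1,4-benzoquinone (10 mol %), CH2Cl2 (5 mM), 40 °C
Reagents that add atoms: none
Why: Ring-closing metathesis between the monosubstituted and the 1,1-disubstituted terminal alkenes, held close by the Z-trisubstituted C4=C5 bond, should give the cycloheptadiene with loss of ethene; the internal trisubstituted alkene is not engaged, benzoquinone suppresses Ru–H migration of the skipped diene, and the carbinol centre is untouched.

Step 5
Reactants: 9 (R)-2,6-dimethylcyclohepta-2,5-dien-1-ol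
Product: 10 (1S,6S)-6-bromo-1,3-dimethylcyclohex-3-ene-1-carbaldehyde
Conditions: NBS (1.05 equiv), (CF3)2CHOH–CH2Cl2 (1:4), −40 °C, dark
Reagents that add atoms: N-bromosuccinimide, O=C1CCC(=O)N1Br
Why: Proposed new method: N-bromosuccinimide, hydrogen-bonded to the hydroxyl, should transfer Br+ to the OH face of C2=C3; as the C2–Br bond of the bromonium ion loosens at the tertiary carbon, the ring bond C1–C7, anti-periplanar on the other face, shifts from C1 to C2 while the oxygen lone pair closes the C=O bond and succinimide takes the proton (semipinacol 1,2-shift), so C1 leaves the ring as CHO. The closest known reaction types are the halonium-induced semipinacol rearrangement of allylic alcohols, known with exocyclic migrating groups and as ring expansion, and the Lewis acid ring contraction of 1-methylcycloalkene oxides to 1-methylcycloalkanecarbaldehydes; new is the migration of an endocyclic bond to a bromonium carbon. The cyclohexene is not closed by a cyclisation but arises from the cycloheptadiene by this suprafacial 1,2-alkyl shift of C7 (retention at C7), a 7→6 contraction. The C–Br stereocentre follows from anti addition of Br and C7 across the ring Z-alkene (Br cis to CHO, trans to CH3) and the quaternary centre from backside attack of C7 on C2; the absolute sense comes from C1 of 9, whose H eclipses the C2 methyl (A1,2 strain) so that O and C7 lie on opposite faces, before C1 itself becomes sp2. The step needs attack at C2=C3 and not at C5=C6, and C–C migration instead of hydride shift or oxirane closure: Br+ exchange between alkenes is reversible in a medium without nucleophile whereas only the allylic bromonium ion is drained irreversibly by the oxygen-assisted shift, the carbinol H lies in the nodal plane of the C2 p-orbital, and OH is syn to bromine and cannot close an oxirane.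

Step 6
Reactants: 10 (1S,6S)-6-bromo-1,3-dimethylcyclohex-3-ene-1-carbaldehyde
Product: 11 (1R,3S,4S,6S)-4-bromo-1,3-dimethyl-7-oxabicyclo[4.1.0]heptane-3-carbaldehyde
Conditions: dimethyldioxirane (1.2 equiv), acetone, −20 °C
Reagents that add atoms: dimethyldioxirane, CC1(C)OO1
Why: Epoxidation of the only alkene by the electrophilic dioxirane: in the favoured half-chair of 10 the formyl group (smallest A value) is axial on C1 and screens its face of C3=C4 while CH3 and Br are equatorial, so oxygen should be delivered anti to CHO and Br; the neutral oxidant leaves the α-quaternary aldehyde alone.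

Step 7
Reactants: 11 (1R,3S,4S,6S)-4-bromo-1,3-dimethyl-7-oxabicyclo[4.1.0]heptane-3-carbaldehyde
Product: 12 (1R,3S,4S,6S)-4-bromo-3-[(E)-2-bromoethenyl]-1,3-dimethyl-7-oxabicyclo[4.1.0]heptane
Conditions: CHBr3 (2 equiv), anhydrous CrBr2 (6 equiv), THF, 0 °C → rt
Reagents that add atoms: bromoform, BrC(Br)Br
Why: Takai olefination: the gem-dichromium species from CHBr3 and Cr(II) adds to the hindered, non-enolisable aldehyde and elimination should give the (E)-bromoalkene; CrBr2 avoids Br/Cl exchange, and the oxirane and the secondary bromide should survive Cr(II) in THF.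

Step 8
Reactants: 12 (1R,3S,4S,6S)-4-bromo-3-[(E)-2-bromoethenyl]-1,3-dimethyl-7-oxabicyclo[4.1.0]heptane
Product: 13 (1S,2S,4R,5S)-2-bromo-1-[(E)-2-bromoethenyl]-4,5-dichloro-1,5-dimethylcyclohexane
Conditions: Ph3PCl2 (2 equiv), toluene, 80 °C
Reagents that add atoms: dichlorotriphenylphosphorane, ClP(Cl)(c1ccccc1)(c1ccccc1)c1ccccc1
Why: Deoxydichlorination of an epoxide with Ph3PCl2 (as in cyclohexene oxide to cis-1,2-dichlorocyclohexane): the oxyphosphonium-activated oxirane is opened by chloride at the tertiary carbon with inversion, then chloride displaces Ph3P=O at the secondary carbon with inversion, so both chlorines should end cis to each other on the face opposite the former oxirane, that is syn to Br and the bromoethenyl group.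

**Compound list**

1 | prop-2-yn-1-ol | C#CCO | starting material
2 | 3-bromoprop-1-ene | C=CCBr | starting material
3 | 4-methyl-2,5-dihydro-1,2-oxamagnesole (cyclic (Z)-alkenylmagnesium alkoxide) | CC1=C[Mg]OC1 | intermediate
4 | (Z)-2-methylhexa-2,5-dien-1-ol | OC/C(C)=C\CC=C | intermediate
5 | (Z)-2-methylhexa-2,5-dienal | O=C/C(C)=C\CC=C | intermediate
6 | 4,4,5,5-tetramethyl-2-(2-methylprop-2-en-1-yl)-1,3,2-dioxaborolane | CC(=C)CB1OC(C)(C)C(C)(C)O1 | starting material
7 | 2-{[(4Z,6R)-5,8-dimethylnona-1,4,8-trien-6-yl]oxy}-4,4,5,5-tetramethyl-1,3,2-dioxaborolane | C=C(C)C[C@@H](OB1OC(C)(C)C(C)(C)O1)/C(C)=C\CC=C | intermediate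
8 | (4Z,6R)-5,8-dimethylnona-1,4,8-trien-6-ol | C=C(C)C[C@@H](O)/C(C)=C\CC=C | intermediate
9 | (R)-2,6-dimethylcyclohepta-2,5-dien-1-ol | CC1=CCC=C(C)C[C@H]1O | intermediate
10 | (1S,6S)-6-bromo-1,3-dimethylcyclohex-3-ene-1-carbaldehyde (Br cis to CHO) | CC1=CC[C@H](Br)[C@](C)(C=O)C1 | intermediate
11 | (1R,3S,4S,6S)-4-bromo-1,3-dimethyl-7-oxabicyclo[4.1.0]heptane-3-carbaldehyde (oxirane trans to CHO and Br) | C[C@@]12C[C@@](C)(C=O)[C@@H](Br)C[C@@H]1O2 | intermediate
12 | (1R,3S,4S,6S)-4-bromo-3-[(E)-2-bromoethenyl]-1,3-dimethyl-7-oxabicyclo[4.1.0]heptane | C[C@@]12C[C@@](C)(/C=C/Br)[C@@H](Br)C[C@@H]1O2 | intermediate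
13 | (1S,2S,4R,5S)-2-bromo-1-[(E)-2-bromoethenyl]-4,5-dichloro-1,5-dimethylcyclohexane | C[C@]1(Cl)C[C@@](C)(/C=C/Br)[C@@H](Br)C[C@H]1Cl | target

**Totals**

Total step count: 8. Longest linear sequence: 8 steps (1 → 13).

**Steps most likely to fail**

1. Step 5 (Proposed new method). What may go wrong: bromination at the more electron-rich C5=C6 bond instead of C2=C3, hydride shift from C1 instead of ring-bond migration, or reaction through the minor conformer with loss of enantiomeric purity.

2. Step 8. What may go wrong: ionisation at the tertiary oxirane carbon (loss of configuration or elimination to an allylic chloride), or E2 instead of the second displacement next to the fully substituted C–Cl carbon. The fallback sets out from 12 and comes back at 13 and forms the two C–Cl bonds in separate operations. Anhydrous HCl in Et2O at −20 °C should open the oxirane at the tertiary carbon with inversion to give the chlorohydrin (1S,2S,4S,5S)-5-bromo-4-[(E)-2-bromoethenyl]-2-chloro-2,4-dimethylcyclohexan-1-ol F2. Triflation (Tf2O, pyridine, CH2Cl2, −30 °C) gives (1S,2S,4S,5S)-5-bromo-4-[(E)-2-bromoethenyl]-2-chloro-2,4-dimethylcyclohexyl trifluoromethanesulfonate F3. SN2 displacement with LiCl in DMF (0 °C → rt) should invert the secondary carbon and give 13.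

3. Step 6. What may go wrong: poor or reversed facial selectivity, the oxidant approaching syn to the formyl group. The fallback sets out from 10 and comes back at 11 and reverses the facial outcome of a direct oxygen transfer. NBS in acetone–water at 0 °C should form the bromonium ion on the face an electrophile prefers, and water should open it at the tertiary carbon from the other face to give the bromohydrin (1S,2S,4R,5R)-2,4-dibromo-5-hydroxy-1,5-dimethylcyclohexane-1-carbaldehyde F1. NaH in THF at 0 °C should then close the oxirane by backside displacement of the new bromide, placing oxygen on the face opposite to the one first attacked and giving 11.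

**Further compounds**

F1 | step 6 | (1S,2S,4R,5R)-2,4-dibromo-5-hydroxy-1,5-dimethylcyclohexane-1-carbaldehyde | C[C@@]1(O)C[C@@](C)(C=O)[C@@H](Br)C[C@H]1Br
F2 | step 8 | (1S,2S,4S,5S)-5-bromo-4-[(E)-2-bromoethenyl]-2-chloro-2,4-dimethylcyclohexan-1-ol | C[C@]1(Cl)C[C@@](C)(/C=C/Br)[C@@H](Br)C[C@@H]1O
F3 | step 8 | (1S,2S,4S,5S)-5-bromo-4-[(E)-2-bromoethenyl]-2-chloro-2,4-dimethylcyclohexyl trifluoromethanesulfonate | C[C@]1(Cl)C[C@@](C)(/C=C/Br)[C@@H](Br)C[C@@H]1OS(=O)(=O)C(F)(F)F
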